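A direct plan would hide the 1,3-diketone in a 1,3-dithiane and join two halves at C2–C3 (C1 = carbinol carbon, C7 = styryl carbon).
The silylated β-keto dithiane enone A1 would be turned into an enolate/2-lithiodithiane dianion (amide base, then t-BuLi) and would open the epoxide A2, itself made by oxazaborolidine reduction of an α-chloro ketone, to give the adduct A3.
Hg(ClO4)2 would then unmask the diketone and buffered fluoride would free the phenols.
Its weakest steps would be: the dianion opening of the epoxide, which has no precedent on an enone-bearing β-keto dithiane and would compete with loss of thiolate from the enolate and with attack of t-BuLi on the enone;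
the dithiane hydrolysis with divalent mercury on the late, acid- and base-labile β-hydroxy enone, a step that only undoes a masking step;
and the masking and protecting sequence as a whole (two silylations, dithiane on and off), which would take about half of the steps without adding a skeletal bond.

**Plan of the new route**
The retrosynthesis cuts C4–C5 and, one stage earlier, the ester bond that stands in for it: the feruloyl unit (C5–C7, ring B = guaiacyl) is first esterified onto the C1 oxygen of an (S)-aldol (C1–C4, ring A = 4-hydroxyphenyl) and is then passed from oxygen to C4.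
The feature that allows this is the 1,5-relation of O(C1) and the C5 carbonyl: O–C1–C2–C3–C4–C5 closes to a six-membered oxane hemiketal, through which the acyl group migrates.
No ring of the target is built; both arenes are bought and the oxane exists only as a transient.
C1 is set by a catalytic formal hydration of an enone (conjugate borylation/oxidation), and no bond to C1 is broken afterwards.
Dithiane, alkyllithium dianion and mercury do not occur; the diketone is never masked and appears only once, as its stable enolate, one step before the end.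

Key step: step 5

Remark: the enol C4=C5 double bond written in the target SMILES belongs to a freely tautomerising β-diketone and is treated as a depiction, not as a stereo-element; C1 (S) and the C6=C7 (E) alkene are the elements to be controlled.

Step 1
Reactants: 1 (E)-4-(4-hydroxyphenyl)but-3-en-2-one
Product: 2 (E)-4-[4-(tert-butyldimethylsilyloxy)phenyl]but-3-en-2-one
Conditions: TBSCl (1.2 equiv), imidazole (2.5 equiv), DMF, 0 °C → rt
Reagents that add atoms: tert-butyldimethylsilyl chloride, CC(C)(C)[Si](C)(C)Cl
Why: Imidazole-promoted O-silylation of the phenol leaves the enone untouched and gives an aryl silyl ether that should tolerate the catalytic alkoxide, the carbodiimide and the lithium amide of the later steps.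

Step 2
Reactants: 2 (E)-4-[4-(tert-butyldimethylsilyloxy)phenyl]but-3-en-2-one
Product: 4 (S)-4-[4-(tert-butyldimethylsilyloxy)phenyl]-4-hydroxybutan-2-one, via (S)-β-boryl ketone 3 (not isolated)
Conditions: CuCl (3 mol %), NaOt-Bu (6 mol %), Josiphos-type ligand 1-[2-(diphenylphosphino)ferrocenyl]ethyldicyclohexylphosphine (3 mol %; the enantiomer that sends boron to the Si face of C4), B2pin2 (1.1 equiv), MeOH (2 equiv), THF, rt; then NaBO3·4H2O (4 equiv), THF/H2O 1:1, 0 °C → rt
Reagents that add atoms: bis(pinacolato)diboron, CC1(C)OB(OC1(C)C)B1OC(C)(C)C(C)(C)O1 (boron of 3); sodium perborate, [Na+].[Na+].O[B-]1(O)OO[B-](O)(O)OO1 (oxygen of 4)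
Why: Copper-catalysed enantioselective conjugate borylation of an acyclic β-aryl enone by a monovalent copper boryl complex of a chiral ferrocenyl diphosphine, followed by perborate oxidation of the C–B bond with retention, amounts to an asymmetric hydration of the enone in which the ligand decides the face of C4 that receives boron (Si face for S) and methanol turns over the copper enolate.

Step 3
Reactants: 5 (E)-ferulic acid [(E)-3-(4-hydroxy-3-methoxyphenyl)prop-2-enoic acid]
Product: 7 (E)-3-[4-(tert-butyldimethylsilyloxy)-3-methoxyphenyl]prop-2-enoic acid, via bis-silylated ferulate 6 (not isolated)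
Conditions: TBSCl (2.4 equiv), imidazole (5 equiv), DMF, rt; then AcOH/THF/H2O 3:1:1, rt
Reagents that add atoms: tert-butyldimethylsilyl chloride, CC(C)(C)[Si](C)(C)Cl
Why: Exhaustive silylation followed by selective hydrolysis of the much more labile silyl ester should leave the phenol protected and the carboxylic acid free for coupling.

Step 4
Reactants: 4 (S)-4-[4-(tert-butyldimethylsilyloxy)phenyl]-4-hydroxybutan-2-one; 7 (E)-3-[4-(tert-butyldimethylsilyloxy)-3-methoxyphenyl]prop-2-enoic acid
Product: 8 (1S)-1-[4-(tert-butyldimethylsilyloxy)phenyl]-3-oxobutyl (2E)-3-[4-(tert-butyldimethylsilyloxy)-3-methoxyphenyl]prop-2-enoate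
Conditions: DCC (1.3 equiv), DMAP (0.1 equiv), CH2Cl2, 0 °C
Reagents that add atoms: none
Why: Steglich esterification acylates the only free hydroxyl through its oxygen, so that no bond to C1 is touched and the centre stays S, while the low temperature and the catalytic amount of DMAP should keep the β-acyloxy ketone from E1cB loss of the carboxylate.

Step 5
Reactants: 8 (1S)-1-[4-(tert-butyldimethylsilyloxy)phenyl]-3-oxobutyl (2E)-3-[4-(tert-butyldimethylsilyloxy)-3-methoxyphenyl]prop-2-enoate
Product: 12 (1S,6E)-7-[4-(tert-butyldimethylsilyloxy)-3-methoxyphenyl]-1-[4-(tert-butyldimethylsilyloxy)phenyl]-1-hydroxyhept-6-ene-3,5-dione (5-enol form), via lithium methyl enolate 9 (not isolated), via oxane hemiketal alkoxide 10 (not isolated), via dilithium alkoxide diketonate 11 (not isolated)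
Conditions: 8 added slowly to LiN(SiMe3)2 (2.5 equiv), THF, −78 °C, then −78 → −30 °C; AcOH (3 equiv), −78 °C; pH 7 phosphate buffer
Reagents that add atoms: none
Why: Anionic 1,5-O→C acyl migration (intramolecular Claisen condensation of a β-acyloxy ketone, the aliphatic counterpart of the Baker–Venkataraman rearrangement): the hindered amide removes a proton from the methyl group, the enolate carbon C4 adds to the ester carbonyl C5, and the tetrahedral intermediate collapses by expelling the C1 oxygen, so that the C4–C5 bond forms and the carbinol is set free in one event. The only ring closed is the transient oxane hemiketal alkoxide (O, C1, C2, C3, C4, C5), by a 6-exo-trig addition, whereas conjugate addition to C7 would need an eight-membered ring and should not compete. No stereocentre is created, and C1 keeps its S configuration because the acyl C–O bond, not the C1–O bond, is cleaved. The selectivity needed is enolisation at C4 and not at C2 (a C2 enolate would expel the carboxylate by E1cB), which the kinetic preference of the bulky amide for the methyl group over the β-branched methylene and the slow inverse addition at −78 °C should secure. The second equivalent of base converts the product into its diketonate, which drives the otherwise reversible Claisen step forward and blocks retro-Claisen, retro-aldol and dehydration until the cold acetic acid quench.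

Step 6
Reactants: 12 (1S,6E)-7-[4-(tert-butyldimethylsilyloxy)-3-methoxyphenyl]-1-[4-(tert-butyldimethylsilyloxy)phenyl]-1-hydroxyhept-6-ene-3,5-dione (5-enol form)
Product: 13 (1S,6E)-1-hydroxy-7-(4-hydroxy-3-methoxyphenyl)-1-(4-hydroxyphenyl)hept-6-ene-3,5-dione (5-enol form; CNP0206527.1)
Conditions: Bu4NF (2.4 equiv), AcOH (3 equiv), THF, 0 °C
Reagents that add atoms: none
Why: Fluoride-mediated cleavage of both aryl silyl ethers, buffered with acetic acid, should keep the β-hydroxy-1,3-diketone and the para-hydroxybenzylic carbinol away from free base and from strong acid, so that neither dehydration nor ionisation at C1 is expected.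

**Compound list**

1 | (E)-4-(4-hydroxyphenyl)but-3-en-2-one | CC(=O)/C=C/c1ccc(O)cc1 | starting material
2 | (E)-4-[4-(tert-butyldimethylsilyloxy)phenyl]but-3-en-2-one | CC(=O)/C=C/c1ccc(O[Si](C)(C)C(C)(C)C)cc1 | intermediate
3 | (S)-4-[4-(tert-butyldimethylsilyloxy)phenyl]-4-(4,4,5,5-tetramethyl-1,3,2-dioxaborolan-2-yl)butan-2-one | CC(=O)C[C@H](B1OC(C)(C)C(C)(C)O1)c1ccc(O[Si](C)(C)C(C)(C)C)cc1 | intermediate
4 | (S)-4-[4-(tert-butyldimethylsilyloxy)phenyl]-4-hydroxybutan-2-one | CC(=O)C[C@H](O)c1ccc(O[Si](C)(C)C(C)(C)C)cc1 | intermediate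
5 | (E)-ferulic acid, (E)-3-(4-hydroxy-3-methoxyphenyl)prop-2-enoic acid | COc1cc(/C=C/C(=O)O)ccc1O | starting material
6 | tert-butyldimethylsilyl (E)-3-[4-(tert-butyldimethylsilyloxy)-3-methoxyphenyl]prop-2-enoate | COc1cc(/C=C/C(=O)O[Si](C)(C)C(C)(C)C)ccc1O[Si](C)(C)C(C)(C)C | intermediate
7 | (E)-3-[4-(tert-butyldimethylsilyloxy)-3-methoxyphenyl]prop-2-enoic acid | COc1cc(/C=C/C(=O)O)ccc1O[Si](C)(C)C(C)(C)C | intermediate
8 | (1S)-1-[4-(tert-butyldimethylsilyloxy)phenyl]-3-oxobutyl (2E)-3-[4-(tert-butyldimethylsilyloxy)-3-methoxyphenyl]prop-2-enoate | CC(=O)C[C@H](OC(=O)/C=C/c1ccc(O[Si](C)(C)C(C)(C)C)c(OC)c1)c1ccc(O[Si](C)(C)C(C)(C)C)cc1 | intermediate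
9 | lithium enolate of 8 on the methyl side (lithium but-1-en-2-olate form) | [Li+].C=C([O-])C[C@H](OC(=O)/C=C/c1ccc(O[Si](C)(C)C(C)(C)C)c(OC)c1)c1ccc(O[Si](C)(C)C(C)(C)C)cc1 | intermediate
10 | lithium (6S)-6-[4-(tert-butyldimethylsilyloxy)phenyl]-2-{(E)-2-[4-(tert-butyldimethylsilyloxy)-3-methoxyphenyl]ethenyl}-4-oxooxan-2-olate (configuration at C2 of the oxane not defined) | [Li+].[O-]C1(/C=C/c2ccc(O[Si](C)(C)C(C)(C)C)c(OC)c2)CC(=O)C[C@@H](c2ccc(O[Si](C)(C)C(C)(C)C)cc2)O1 | intermediate
11 | dilithium C1-alkoxide/3,5-diketonate of 12 | [Li+].[Li+].COc1cc(/C=C/C([O-])=C\C(=O)C[C@H]([O-])c2ccc(O[Si](C)(C)C(C)(C)C)cc2)ccc1O[Si](C)(C)C(C)(C)C | intermediate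
12 | (1S,6E)-7-[4-(tert-butyldimethylsilyloxy)-3-methoxyphenyl]-1-[4-(tert-butyldimethylsilyloxy)phenyl]-1-hydroxyhept-6-ene-3,5-dione, 5-enol form | COc1cc(/C=C/C(O)=C\C(=O)C[C@H](O)c2ccc(O[Si](C)(C)C(C)(C)C)cc2)ccc1O[Si](C)(C)C(C)(C)C | intermediate
13 | (1S,6E)-1-hydroxy-7-(4-hydroxy-3-methoxyphenyl)-1-(4-hydroxyphenyl)hept-6-ene-3,5-dione, 5-enol form (CNP0206527.1) | COc1cc(/C=C/C(O)=C\C(=O)C[C@H](O)c2ccc(O)cc2)ccc1O | target

**Step count**

Total steps: 6. Longest linear sequence: 5 (steps 1, 2, 4, 5, 6).

**Steps most likely to fail**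

1. Step 5 (acyl migration). What may go wrong: proton transfer to the C2 enolate followed by E1cB expulsion of the carboxylate, or sluggish addition of the enolate to the electron-rich cinnamate. The fallback is an intermolecular Claisen condensation on an O-protected ketone and sets out from 4 and 7. Compound 4 would be silylated (Et3SiCl, imidazole, CH2Cl2) to (S)-4-[4-(tert-butyldimethylsilyloxy)phenyl]-4-(triethylsilyloxy)butan-2-one F1, and 7 would be activated with 1,1'-carbonyldiimidazole (THF, rt) to the acyl imidazolide (E)-3-[4-(tert-butyldimethylsilyloxy)-3-methoxyphenyl]-1-(imidazol-1-yl)prop-2-en-1-one F2. The kinetic lithium enolate of F1 (LiN(SiMe3)2, 2.2 equiv, THF, −78 °C) would be acylated at carbon by F2 to give the tris-silylated diketone (1S,6E)-7-[4-(tert-butyldimethylsilyloxy)-3-methoxyphenyl]-1-[4-(tert-butyldimethylsilyloxy)phenyl]-1-(triethylsilyloxy)hept-6-ene-3,5-dione F3. Bu4NF/AcOH in THF would then remove all three silyl groups, so that the fallback comes back to the route at 13. A C2 enolate of F1 has no good leaving group and should simply be reprotonated.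

2. Step 4 (esterification). What may go wrong: base-induced E1cB elimination of the freshly formed β-acyloxy ketone under the acylation catalyst, or slow acylation of the hindered benzylic alcohol. The fallback is an anionic acylation telescoped into the key step, so that 8 is never exposed to an amine or to chromatography; it sets out from 4 and 7. Compound 7 would be converted with (COCl)2 and catalytic DMF (CH2Cl2, 0 °C) into (E)-3-[4-(tert-butyldimethylsilyloxy)-3-methoxyphenyl]prop-2-enoyl chloride F4. Compound 4 would be deprotonated at oxygen (LiN(SiMe3)2, 1.05 equiv, THF, −78 °C) and acylated with F4 to give 8 in the flask, which would be treated at once with more LiN(SiMe3)2 (2.5 equiv) as in step 5. The fallback comes back to the route at 12.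

3. Step 2 (borylation/oxidation). What may go wrong: insufficient facial selectivity on this electron-rich β-aryl enone, or loss of the aryl silyl ether and retro-aldol cleavage during the basic oxidative work-up. The fallback sets C1 by C–C bond formation instead and sets out from 2. Ozonolysis (O3, CH2Cl2/MeOH, −78 °C; Me2S) would give 4-(tert-butyldimethylsilyloxy)benzaldehyde F5, which is also an article of commerce. An enamine-catalysed direct aldol reaction of F5 with acetone (used as co-solvent) under a D-proline-derived amide catalyst, the series that should give the S aldol of aryl aldehydes, would come back to the route at 4.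

**Further compounds**

F1 | step 5 | (S)-4-[4-(tert-butyldimethylsilyloxy)phenyl]-4-(triethylsilyloxy)butan-2-one | CC(=O)C[C@H](O[Si](CC)(CC)CC)c1ccc(O[Si](C)(C)C(C)(C)C)cc1
F2 | step 5 | (E)-3-[4-(tert-butyldimethylsilyloxy)-3-methoxyphenyl]-1-(imidazol-1-yl)prop-2-en-1-one | COc1cc(/C=C/C(=O)n2ccnc2)ccc1O[Si](C)(C)C(C)(C)C
F3 | step 5 | (1S,6E)-7-[4-(tert-butyldimethylsilyloxy)-3-methoxyphenyl]-1-[4-(tert-butyldimethylsilyloxy)phenyl]-1-(triethylsilyloxy)hept-6-ene-3,5-dione, 5-enol form | COc1cc(/C=C/C(O)=C\C(=O)C[C@H](O[Si](CC)(CC)CC)c2ccc(O[Si](C)(C)C(C)(C)C)cc2)ccc1O[Si](C)(C)C(C)(C)C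
F4 | step 4 | (E)-3-[4-(tert-butyldimethylsilyloxy)-3-methoxyphenyl]prop-2-enoyl chloride | COc1cc(/C=C/C(Cl)=O)ccc1O[Si](C)(C)C(C)(C)C
F5 | step 2 | 4-(tert-butyldimethylsilyloxy)benzaldehyde | O=Cc1ccc(O[Si](C)(C)C(C)(C)C)cc1
A1 | direct plan | (E)-1-(1,3-dithian-2-yl)-4-[3-methoxy-4-(triisopropylsilyloxy)phenyl]but-3-en-2-one | COc1cc(/C=C/C(=O)CC2SCCCS2)ccc1O[Si](C(C)C)(C(C)C)C(C)C
A2 | direct plan | (R)-2-[4-(triisopropylsilyloxy)phenyl]oxirane | C1[C@H](O1)c1ccc(O[Si](C(C)C)(C(C)C)C(C)C)cc1
A3 | direct plan | (E)-1-{2-[(2S)-2-hydroxy-2-[4-(triisopropylsilyloxy)phenyl]ethyl]-1,3-dithian-2-yl}-4-[3-methoxy-4-(triisopropylsilyloxy)phenyl]but-3-en-2-one | COc1cc(/C=C/C(=O)CC2(C[C@H](O)c3ccc(O[Si](C(C)C)(C(C)C)C(C)C)cc3)SCCCS2)ccc1O[Si](C(C)C)(C(C)C)C(C)C
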